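Assumption: all bicyclic compounds are named with the atom numbering of the target's tetralin (C1 aryl-bearing carbon, C2 and C3 the carbons bearing C9 and C10, C4 the benzylic CH2, ring A = C4a–C8a). In this numbering the SMILES of the target corresponds to (1R,2S,3S).

## Analysis of the target

Target 21 is an aryltetralin lignan. Ring A is a benzene ring with three contiguous oxygen substituents (OMe on C5 and C6, free OH on C7), fused through C4a and C8a to the saturated ring B. Ring B carries a 4-hydroxy-3-methoxyphenyl (guaiacyl) ring on C1, hydroxymethyl groups on C2 (C9) and C3 (C10), and a benzylic CH2 at C4. The three stereocentres C1, C2 and C3 are contiguous and all-trans, so the aryl group, C9 and C10 alternate between the two faces of ring B. None of them is next to a carbonyl group in the target, so none can be corrected by equilibration at the end. The sensitive groups are two free phenols on electron-rich rings, two primary alcohols and the doubly benzylic C1–H; all four hydroxyls call for one protecting group that comes off without touching C1. The difficulties are three: telling the C7 oxygen apart from the two methyl ethers, closing ring B at C8a (the least nucleophilic free position of ring A, para only to the twisted central methoxy group), and making the hindered C1–aryl bond trans to C9 while C9 is trans to C10. The strategy rests on the vicinal trans pair C1–aryl / C2–C9. This is the pattern left by anti addition of a migrating aryl group and a one-carbon electrophile across a C1=C2 alkenyl boronate, with boron marking the place of the later C1–H.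

## Retrosynthetic reasoning

**21 from 20.** The four O–benzyl bonds of the tetrabenzyl ether 20 are cut last. One hydrogenolysis frees both phenols and both alcohols. Benzyl ethers are chosen because they survive organolithium, fluoride and palladium-catalysed borylation conditions.

**20 from 19.** The C1–H bond is traced back to the C1–B bond of the tertiary boronate 19. Protodeboronation of a tertiary diarylalkyl boronate with retention puts hydrogen where boron was. Boron in 19 is cis to C9, so the aryl group stays trans to C9.

**19 from 13, 17 and 16 (through 18).** The C1–aryl and C2–C9 bonds are cut together. This is preferred to the ring-closing cuts at C1–C8a or C1–C2 because it leaves ring B as the simple bicyclic alkenyl boronate 13 and lets the aryl ring and C9 arrive as separate small reagents. Forward, aryllithium 17 must add to boron of 13 to give boronate complex 18. The oxocarbenium ion from benzyl chloromethyl ether 16 must then attack C2 anti to the C3 substituent, and the aryl group must shift from boron to C1 anti to the new bond. Two bonds and two stereocentres are gained from the single stereocentre C3.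

**13 from 11 and 12.** The C1–B bond comes from the enol triflate 11 by palladium-catalysed borylation with bis(pinacolato)diboron 12. This is a standard way to turn a ketone-derived C1=C2–O unit into C1=C2–B.

**11 from 10, 9 and 8.** These are functional-group changes at C10 and C1. Benzyl ether 11 comes from alcohol 10, alcohol 10 from ester 9 by hydride reduction, and enol triflate 9 from keto ester 8. C10 is kept as an ester until ring B exists. An ether oxygen at C10 would sit five atoms from the acylating carbon and would capture it as a γ-lactone with loss of its benzyl group. Triflation comes before reduction so that the ketone is masked and only the ester is reduced.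

**8 from 6 (through 7).** The C1–C8a bond is cut. Forward, the acid chloride 7 of half-ester 6 acylates ring A intramolecularly. Only C8a can be reached through a six-membered transition state, so regiochemistry is not in question.

**6 from 5.** The C3–H bond, and with it the absolute configuration, comes from asymmetric hydrogenation of the alkylidene succinate half-ester 5. The free carboxyl group serves as the binding site for the catalyst.

**5 from 3 and 4.** The C3=C4 double bond is cut by a Stobbe disconnection into aldehyde 3 and dimethyl succinate 4. The condensation leaves the free acid on the CH2 arm (the later C1) and the ester on the later C10, which is the differentiation the ring closure needs.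

**3 from 2 and 1; 17 from 15 and 14.** Aldehyde 3 comes from 2,3,4-trihydroxybenzaldehyde 1 by selective benzylation of the 4-OH (giving 2) and methylation of the other two. This solves the differentiation of the C7 oxygen at the very start. Aryllithium 17 comes from bromide 15, the benzyl ether of 4-bromo-2-methoxyphenol 14.

## Alternatives that were turned down

**Alternative 1: oxidative radical bicyclization.**
- Disconnection: C2–C3 and C1–C8a of the lactone-fused tetralin A2, leading back to the open-chain cinnamyl malonamate A1.
- Forward key step: a one-electron oxidant (Mn(OAc)3, with Cu(OAc)2 as co-oxidant) turns the malonyl carbon C3 of A1 into a radical. It adds 5-exo to the alkene (C2–C3, lactone ring). The resulting C1 benzylic radical attacks C8a of ring A (ring B), and oxidation restores aromaticity.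
- For it: two rings, two C–C bonds and three stereocentres arise in one step from a precursor assembled by simple acylations. On this point it is stronger than the chosen route, whose key step closes no ring.
- Against it for this target:
  - C3 of A2 is quaternary and carries a carbonyl carbon that is not in the target. It has to be removed through hydrolysis of a hindered amide and decarboxylation.
  - After that, C3 is an enolizable centre α to a γ-lactone fused across C2–C3. Such a lactone is more stable cis-fused, whereas the target needs C9 and C10 trans.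
  - The face selectivity of a planar malonyl radical rests on a remote pyrrolidine amide, of the handedness that gives A2.
  - Ester-tethered radicals cyclize slowly because the ester prefers the conformation that holds radical and alkene apart.
  - The C1 radical has to attack the least activated position of ring A.
- Comparison: the chosen strategy offers no sacrificial carbon, a C3 centre set by a catalytic hydrogenation and no longer enolizable after the ester reduction, and a stereospecific relay to C2 and C1.

**Alternative 2: enamine closure onto a quinone methide.**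
- Disconnection: C1–C2 of aldehyde A4, leading back to the diarylmethane aldehyde A3.
- Forward key step: Ag2O oxidizes the 4-hydroxybenzyl unit of A3, so that C1 becomes the exocyclic carbon of a para-quinone methide. Condensation of the aldehyde with a secondary amine makes C2 nucleophilic, and C2 adds to C1, closing ring B.
- For it: the closure copies the biosynthetic logic. C2 is α to an aldehyde in A4 and settles trans to both neighbours under thermodynamic control. A4 already has the free guaiacyl phenol and needs only reduction and debenzylation. In security at C2 and in brevity after the key step it is as strong as or stronger than the chosen route.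
- Against it for this target:
  - A3 needs ring A benzylated at C8a next to the side chain at C4a. C8a is the least nucleophilic position of ring A, so this pentasubstituted arene requires its own lengthy synthesis.
  - The oxidation must be selective in the presence of an enolizable aldehyde and an amine. Secondary amines add to quinone methides at the exocyclic carbon, enamines are themselves oxidized, and a quinone methide without blocking ortho groups tends to dimerize or add water.
- Comparison: the chosen strategy offers a precursor that comes from a routine Friedel–Crafts ring closure, a late convergent union of three components and no redox step at the critical stage.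

**Alternative 3: aryne insertion into a cyclobutanone.**
- Disconnection: C1–C8a and C4–C4a of tetralone A7, leading back to cyclobutanone A5 and the silyl aryl triflate A6.
- Forward key step: fluoride releases the aryne from A6. The enolate carbon C1 of A5 adds to C8a (the aryne carbon remote from the C5 methoxy group), the C4a anion closes onto the carbonyl C4, and the benzocyclobutenoxide opens to ring B.
- For it: ring B is formed while two fragments of similar size are joined, and the aryl–C1 bond is already present in A5. It is more convergent in ring construction than the chosen route.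
- Against it for this target:
  - Both partners are elaborate. A5 is a trisubstituted cyclobutanone with defined trans substituents, and A6 is a hexasubstituted benzene.
  - Insertion of arynes into C–C bonds is established for activated 1,3-dicarbonyl compounds, not for simple ketone enolates, so its novelty risk is at least as high as that of the chosen step.
  - The configuration at C1 is decided by protonation of a diarylmethyl carbanion after the fragmentation, outside the control of the bond-forming events.
  - A7 carries a C4 ketone that has to be removed.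
- Comparison: the chosen strategy offers one simple precursor and two small reagents, fixes C1 and C2 in a stereospecific anti addition and needs no later deoxygenation.

Key step: step 11

## Route

**Step 1**
Reactants: 1 2,3,4-trihydroxybenzaldehyde
Product: 2 4-(benzyloxy)-2,3-dihydroxybenzaldehyde
Conditions: BnBr (1.0 equiv), NaHCO3, DMF, 40 °C
Reagents that add atoms: benzyl bromide, BrCc1ccccc1
Why: Selective phenol O-alkylation: the 4-OH, para to the formyl group, is the most acidic and the 2-OH is held in a hydrogen bond to the carbonyl, so a weak base and one equivalent of halide should alkylate O4.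

**Step 2**
Reactants: 2 4-(benzyloxy)-2,3-dihydroxybenzaldehyde
Product: 3 4-(benzyloxy)-2,3-dimethoxybenzaldehyde
Conditions: MeI (3 equiv), K2CO3, DMF, 40 °C
Reagents that add atoms: iodomethane, CI
Why: Williamson methylation of both remaining phenols; the aldehyde and the benzyl ether are inert.

**Step 3**
Reactants: 3 4-(benzyloxy)-2,3-dimethoxybenzaldehyde; 4 dimethyl succinate
Product: 5 (E)-4-[4-(benzyloxy)-2,3-dimethoxyphenyl]-3-(methoxycarbonyl)but-3-enoic acid
Conditions: NaOMe, MeOH, reflux; then aq. HCl
Reagents that add atoms: none
Why: Stobbe condensation: aldol addition, lactonization and E1cB ring opening should give the half-ester with the free acid on the CH2 arm, the carboxyl that later closes ring B; the E isomer is expected to predominate.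

**Step 4**
Reactants: 5 (E)-4-[4-(benzyloxy)-2,3-dimethoxyphenyl]-3-(methoxycarbonyl)but-3-enoic acid
Product: 6 (S)-4-[4-(benzyloxy)-2,3-dimethoxyphenyl]-3-(methoxycarbonyl)butanoic acid
Conditions: [Rh(cod)((R,R)-Et-DuPHOS)]BF4 (0.5 mol%), NaOMe (10 mol%), H2 (5 bar), MeOH, rt
Reagents that add atoms: none
Why: Rhodium–bisphospholane asymmetric hydrogenation of a β-aryl itaconate half-ester sets C3: the carboxylate and the alkene chelate rhodium and the (R,R) ligand is the antipode expected to give the (S) acid, since this catalyst family gives the (R) series with the (S,S) ligand. E and Z isomers converge under these conditions and the homogeneous catalyst leaves the aryl benzyl ether intact.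

**Step 5**
Reactants: 6 (S)-4-[4-(benzyloxy)-2,3-dimethoxyphenyl]-3-(methoxycarbonyl)butanoic acid
Product: 8 methyl (3S)-7-(benzyloxy)-5,6-dimethoxy-1-oxotetralin-3-carboxylate, via acid chloride 7 (not isolated)
Conditions: (COCl)2, DMF (cat.), CH2Cl2, 0 °C → rt; concentrate; SnCl4, CH2Cl2, −20 → 0 °C
Reagents that add atoms: none
Why: Intramolecular Friedel–Crafts acylation; only C8a can be reached through a six-membered transition state and it is para to the C6 methoxy group. C10 is an ester here so that no ether oxygen can capture the acylating carbon as a lactone, and C3 is not enolized under these acidic conditions.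

**Step 6**
Reactants: 8 methyl (3S)-7-(benzyloxy)-5,6-dimethoxy-1-oxotetralin-3-carboxylate
Product: 9 methyl (3S)-7-(benzyloxy)-5,6-dimethoxy-1-(trifluoromethylsulfonyloxy)-3,4-dihydronaphthalene-3-carboxylate
Conditions: Tf2O, 2,6-di-tert-butyl-4-methylpyridine, CH2Cl2, 0 °C → rt
Reagents that add atoms: trifluoromethanesulfonic anhydride, O=S(=O)(OS(=O)(=O)C(F)(F)F)C(F)(F)F
Why: O-triflation of the aryl ketone with a hindered pyridine gives the only possible enol triflate (C1=C2); no enolate is formed, so the C3–H next to the ester is not exchanged.

**Step 7**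
Reactants: 9 methyl (3S)-7-(benzyloxy)-5,6-dimethoxy-1-(trifluoromethylsulfonyloxy)-3,4-dihydronaphthalene-3-carboxylate
Product: 10 (3S)-7-(benzyloxy)-3-(hydroxymethyl)-5,6-dimethoxy-3,4-dihydronaphthalen-1-yl trifluoromethanesulfonate
Conditions: i-Bu2AlH (2.5 equiv), CH2Cl2, −78 °C; aq. KNaC4H4O6 work-up
Reagents that add atoms: none
Why: Hydride reduction of the ester to the primary alcohol; vinyl triflates are inert to i-Bu2AlH at low temperature and the excess of hydride keeps the intermediate aldehyde from accumulating. From here on C3 is no longer enolizable.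

**Step 8**
Reactants: 10 (3S)-7-(benzyloxy)-3-(hydroxymethyl)-5,6-dimethoxy-3,4-dihydronaphthalen-1-yl trifluoromethanesulfonate
Product: 11 (3S)-7-(benzyloxy)-3-(benzyloxymethyl)-5,6-dimethoxy-3,4-dihydronaphthalen-1-yl trifluoromethanesulfonate
Conditions: BnOC(=NH)CCl3, TfOH (cat.), CH2Cl2–cyclohexane, 0 °C → rt
Reagents that add atoms: benzyl 2,2,2-trichloroacetimidate, N=C(OCc1ccccc1)C(Cl)(Cl)Cl
Why: Acid-catalysed O-benzylation with the imidate avoids an alkoxide that could attack the triflate sulfur; the vinyl triflate tolerates catalytic acid.

**Step 9**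
Reactants: 11 (3S)-7-(benzyloxy)-3-(benzyloxymethyl)-5,6-dimethoxy-3,4-dihydronaphthalen-1-yl trifluoromethanesulfonate; 12 bis(pinacolato)diboron
Product: 13 2-[(3S)-7-(benzyloxy)-3-(benzyloxymethyl)-5,6-dimethoxy-3,4-dihydronaphthalen-1-yl]-4,4,5,5-tetramethyl-1,3,2-dioxaborolane
Conditions: PdCl2(dppf) (3 mol%), dppf (3 mol%), KOAc, 1,4-dioxane, 80 °C
Reagents that add atoms: none
Why: Miyaura borylation: oxidative addition of the vinyl triflate to zerovalent palladium, acetate-assisted transmetalation with the diboron and reductive elimination; ethers and the stereocentre are untouched.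

**Step 10**
Reactants: 14 4-bromo-2-methoxyphenol
Product: 15 1-(benzyloxy)-4-bromo-2-methoxybenzene
Conditions: BnBr, K2CO3, acetone, reflux
Reagents that add atoms: benzyl bromide, BrCc1ccccc1
Why: Williamson ether synthesis on a simple phenol.

**Step 11**
Reactants: 15 1-(benzyloxy)-4-bromo-2-methoxybenzene; 13 2-[(3S)-7-(benzyloxy)-3-(benzyloxymethyl)-5,6-dimethoxy-3,4-dihydronaphthalen-1-yl]-4,4,5,5-tetramethyl-1,3,2-dioxaborolane; 16 benzyl chloromethyl ether
Product: 19 2-[(1R,2R,3S)-7-(benzyloxy)-1-[4-(benzyloxy)-3-methoxyphenyl]-2,3-bis(benzyloxymethyl)-5,6-dimethoxytetralin-1-yl]-4,4,5,5-tetramethyl-1,3,2-dioxaborolane, via aryllithium 17 (not isolated), via lithium boronate complex 18 (not isolated)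
Conditions: 15 (1.05 equiv), t-BuLi (2.1 equiv), THF, −78 °C; 13 (1.0 equiv) in THF, −78 °C, 30 min; 16 (1.5 equiv), −78 → 0 °C
Reagents that add atoms: none
Why: Proposed new method: bromine–lithium exchange gives 17, which adds to the vacant orbital on boron of 13 to form the tetracoordinate boronate 18; the electron-rich B–C1 bond makes C2 nucleophilic, the benzyloxymethyl oxocarbenium ion released from 16 (ionization helped by Li+ and loss of LiCl) bonds to C2, and the aryl group shifts from boron to C1 anti-periplanar to the forming C2–C9 bond, leaving boron on C1. The closest known reaction type is the electrophile-induced 1,2-metallate rearrangement of alkenyl boronate complexes, in which a migrating carbon group and a selenium, iminium or stabilized carbenium electrophile add anti across the double bond; new here are an α-chloro ether as the electrophile and a cyclic styrenyl boronate with an allylic stereocentre. No ring is closed. C2 is controlled by the C3 benzyloxymethyl group, which shields one face so that the electrophile enters anti to it, the same 1,2-induction that makes alkylation of 3-substituted cyclohexanone enolates trans-selective; C1 is then fixed by the stereospecific anti migration, so the aryl group ends trans to C9 and boron cis to it. The step needs chemoselectivity for C2 over the ipso carbon of the electron-rich aryl group on boron and over the pinacolate oxygens, which the styrenyl π bond, activated by the boronate and conjugated with ring A, should secure, and regioselectivity for C2 over C1, which follows from boron being on C1. t-BuLi in two equivalents leaves no alkyl bromide and no excess alkyllithium to compete for boron or for 16.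

**Step 12**
Reactants: 19 2-[(1R,2R,3S)-7-(benzyloxy)-1-[4-(benzyloxy)-3-methoxyphenyl]-2,3-bis(benzyloxymethyl)-5,6-dimethoxytetralin-1-yl]-4,4,5,5-tetramethyl-1,3,2-dioxaborolane
Product: 20 (1R,2S,3S)-7-(benzyloxy)-1-[4-(benzyloxy)-3-methoxyphenyl]-2,3-bis(benzyloxymethyl)-5,6-dimethoxytetralin
Conditions: CsF (1.5 equiv), H2O (1.1 equiv), 1,4-dioxane, 45 °C
Reagents that add atoms: none
Why: Fluoride-promoted protodeboronation of a tertiary diarylalkyl pinacol boronate; the ate complex passes C1 to a proton of bound water on the face boron occupied (retention), so C1–H ends cis to C9 and the aryl group stays trans to it.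

**Step 13**
Reactants: 20 (1R,2S,3S)-7-(benzyloxy)-1-[4-(benzyloxy)-3-methoxyphenyl]-2,3-bis(benzyloxymethyl)-5,6-dimethoxytetralin
Product: 21 (1R,2S,3S)-1-(4-hydroxy-3-methoxyphenyl)-2,3-bis(hydroxymethyl)-5,6-dimethoxytetralin-7-ol (CNP0197710.1)
Conditions: H2 (1 atm), Pd/C (10 wt%), EtOAc–MeOH, rt
Reagents that add atoms: none
Why: Hydrogenolysis of two aryl and two alkyl benzyl ethers; the methyl ethers, the diarylmethine C–H and the three stereocentres are inert under these conditions.

## Compound list

1 | 2,3,4-trihydroxybenzaldehyde | O=Cc1ccc(O)c(O)c1O | starting material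
2 | 4-(benzyloxy)-2,3-dihydroxybenzaldehyde | O=Cc1ccc(OCc2ccccc2)c(O)c1O | intermediate
3 | 4-(benzyloxy)-2,3-dimethoxybenzaldehyde | O=Cc1ccc(OCc2ccccc2)c(OC)c1OC | intermediate
4 | dimethyl succinate | COC(=O)CCC(=O)OC | starting material
5 | (E)-4-[4-(benzyloxy)-2,3-dimethoxyphenyl]-3-(methoxycarbonyl)but-3-enoic acid | COC(=O)/C(CC(=O)O)=C/c1ccc(OCc2ccccc2)c(OC)c1OC | intermediate
6 | (S)-4-[4-(benzyloxy)-2,3-dimethoxyphenyl]-3-(methoxycarbonyl)butanoic acid | COC(=O)[C@H](CC(=O)O)Cc1ccc(OCc2ccccc2)c(OC)c1OC | intermediate
7 | methyl (S)-2-[4-(benzyloxy)-2,3-dimethoxybenzyl]-4-chloro-4-oxobutanoate (acid chloride of 6) | COC(=O)[C@H](CC(=O)Cl)Cc1ccc(OCc2ccccc2)c(OC)c1OC | intermediate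
8 | methyl (3S)-7-(benzyloxy)-5,6-dimethoxy-1-oxotetralin-3-carboxylate | COC(=O)[C@@H]1CC(=O)c2cc(OCc3ccccc3)c(OC)c(OC)c2C1 | intermediate
9 | methyl (3S)-7-(benzyloxy)-5,6-dimethoxy-1-(trifluoromethylsulfonyloxy)-3,4-dihydronaphthalene-3-carboxylate | COC(=O)[C@@H]1C=C(OS(=O)(=O)C(F)(F)F)c2cc(OCc3ccccc3)c(OC)c(OC)c2C1 | intermediate
10 | (3S)-7-(benzyloxy)-3-(hydroxymethyl)-5,6-dimethoxy-3,4-dihydronaphthalen-1-yl trifluoromethanesulfonate | OC[C@@H]1C=C(OS(=O)(=O)C(F)(F)F)c2cc(OCc3ccccc3)c(OC)c(OC)c2C1 | intermediate
11 | (3S)-7-(benzyloxy)-3-(benzyloxymethyl)-5,6-dimethoxy-3,4-dihydronaphthalen-1-yl trifluoromethanesulfonate | O=S(=O)(OC1=C[C@@H](COCc2ccccc2)Cc2c(OC)c(OC)c(OCc3ccccc3)cc21)C(F)(F)F | intermediate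
12 | bis(pinacolato)diboron | CC1(C)OB(OC1(C)C)B1OC(C)(C)C(C)(C)O1 | starting material
13 | 2-[(3S)-7-(benzyloxy)-3-(benzyloxymethyl)-5,6-dimethoxy-3,4-dihydronaphthalen-1-yl]-4,4,5,5-tetramethyl-1,3,2-dioxaborolane | CC1(C)OB(C2=C[C@@H](COCc3ccccc3)Cc3c(OC)c(OC)c(OCc4ccccc4)cc32)OC1(C)C | intermediate
14 | 4-bromo-2-methoxyphenol | COc1cc(Br)ccc1O | starting material
15 | 1-(benzyloxy)-4-bromo-2-methoxybenzene | COc1cc(Br)ccc1OCc1ccccc1 | intermediate
16 | benzyl chloromethyl ether | ClCOCc1ccccc1 | starting material
17 | 4-(benzyloxy)-3-methoxyphenyllithium | [Li]c1ccc(OCc2ccccc2)c(OC)c1 | intermediate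
18 | lithium [4-(benzyloxy)-3-methoxyphenyl][(3S)-7-(benzyloxy)-3-(benzyloxymethyl)-5,6-dimethoxy-3,4-dihydronaphthalen-1-yl](pinacolato)borate | [Li+].COc1cc(ccc1OCc1ccccc1)[B-]1(OC(C)(C)C(C)(C)O1)C1=C[C@@H](COCc2ccccc2)Cc2c(OC)c(OC)c(OCc3ccccc3)cc21 | intermediate
19 | 2-[(1R,2R,3S)-7-(benzyloxy)-1-[4-(benzyloxy)-3-methoxyphenyl]-2,3-bis(benzyloxymethyl)-5,6-dimethoxytetralin-1-yl]-4,4,5,5-tetramethyl-1,3,2-dioxaborolane | COc1cc([C@]2(B4OC(C)(C)C(C)(C)O4)c3cc(OCc4ccccc4)c(OC)c(OC)c3C[C@H](COCc3ccccc3)[C@H]2COCc2ccccc2)ccc1OCc1ccccc1 | intermediate
20 | (1R,2S,3S)-7-(benzyloxy)-1-[4-(benzyloxy)-3-methoxyphenyl]-2,3-bis(benzyloxymethyl)-5,6-dimethoxytetralin | COc1cc([C@@H]2c3cc(OCc4ccccc4)c(OC)c(OC)c3C[C@H](COCc3ccccc3)[C@H]2COCc2ccccc2)ccc1OCc1ccccc1 | intermediate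
21 | (1R,2S,3S)-1-(4-hydroxy-3-methoxyphenyl)-2,3-bis(hydroxymethyl)-5,6-dimethoxytetralin-7-ol (CNP0197710.1) | COc1cc([C@@H]2c3cc(O)c(OC)c(OC)c3C[C@H](CO)[C@H]2CO)ccc1O | target

## Step count and least certain steps

Total: 13 steps. Longest linear sequence: 12 steps (steps 1–9 and 11–13 from 1); step 10 is a one-step side branch.

**Step 11 (key step).**
- What may go wrong: the oxocarbenium ion may attack the ipso carbon of the electron-rich aryl group on boron (aryl transfer instead of migration), because such aryl groups are themselves good nucleophiles in boronate complexes. Facial selectivity at C2 may be poor, because the half-chair is flexible and the directing C3 substituent is small. The chloro ether may also ionize too little in THF.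
- Fallback (known chemistry, bonds at C1 made in the reverse order), setting out from 13 and returning at 21:
  - Oxidation of the alkenyl boronate with NaBO3·4H2O in THF–H2O should give (3S)-7-(benzyloxy)-3-(benzyloxymethyl)-5,6-dimethoxy-1-tetralone F1.
  - Its lithium enolate (LiN(SiMe3)2, THF, −78 °C) should be alkylated by 16 anti to the C3 substituent, at a carbon that can also equilibrate, to give (2S,3S)-7-(benzyloxy)-2,3-bis(benzyloxymethyl)-5,6-dimethoxy-1-tetralone F2.
  - NaBH4 in MeOH should give (2S,3S)-7-(benzyloxy)-2,3-bis(benzyloxymethyl)-5,6-dimethoxytetralin-1-ol F3.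
  - BF3·OEt2 in CH2Cl2 with an excess of 2-methoxyphenol should ionize C1. The phenol should attack the cation, which is stabilized by the C6 methoxy group, through its position para to OH and anti to the C2 substituent, giving (1R,2S,3S)-7-(benzyloxy)-2,3-bis(benzyloxymethyl)-1-(4-hydroxy-3-methoxyphenyl)-5,6-dimethoxytetralin F4.
  - The conditions of step 13 should convert F4 into 21.

**Step 12.**
- What may go wrong: configuration at C1 may erode if the C–B bond breaks to a free diarylmethyl carbanion before the proton is transferred. A planar C1 would be protonated anti to the C2 substituent, which leads to the 1,2-cis epimer. Steric shielding of the tertiary boron may also slow the reaction.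
- Fallback, setting out from 19 and returning at 21:
  - Oxidation with NaBO3·4H2O in THF–H2O (retention) should give (1S,2S,3S)-7-(benzyloxy)-1-[4-(benzyloxy)-3-methoxyphenyl]-2,3-bis(benzyloxymethyl)-5,6-dimethoxytetralin-1-ol F5.
  - Hydrogenolysis over Raney nickel (H2, EtOH) should replace the tertiary benzylic C–OH by C–H with retention, which is the usual course on nickel, whereas palladium tends to invert.
  - The same treatment, finished if needed with the conditions of step 13, should remove the benzyl ethers and give 21.

**Step 4.**
- What may go wrong: enantioface selection may be too low or reversed. The sense is assigned by analogy with simpler β-aryl itaconate half-esters, and the ortho methoxy group may disturb binding.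
- Fallback (auxiliary control in place of catalyst control), setting out from 3 and returning at 6:
  - NaBH4 in MeOH should give [4-(benzyloxy)-2,3-dimethoxyphenyl]methanol F6, and PBr3 in Et2O at 0 °C should give 1-(benzyloxy)-4-(bromomethyl)-2,3-dimethoxybenzene F7.
  - (S)-4-Benzyl-2-oxazolidinone is acylated with 4-tert-butoxy-4-oxobutanoic acid (pivaloyl chloride, Et3N, LiCl, THF) to give tert-butyl 4-[(4S)-4-benzyl-2-oxo-1,3-oxazolidin-3-yl]-4-oxobutanoate F8.
  - The chelated Z sodium enolate of F8 (NaN(SiMe3)2, THF, −78 °C) should be alkylated by F7 on the face away from the auxiliary benzyl group. This gives tert-butyl (3S)-4-[4-(benzyloxy)-2,3-dimethoxyphenyl]-3-{[(4S)-4-benzyl-2-oxo-1,3-oxazolidin-3-yl]carbonyl}butanoate F9, whose new centre has the configuration of C3.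
  - MeOMgBr in MeOH at 0 °C should exchange the auxiliary for methoxide to give 4-tert-butyl 1-methyl (2S)-2-[4-(benzyloxy)-2,3-dimethoxybenzyl]butanedioate F10.
  - CF3CO2H in CH2Cl2 at 0 °C should cleave the tert-butyl ester to 6.

**Step 5.**
- What may go wrong: the aryl benzyl ether may be lost under SnCl4 and HCl. Closure may be sluggish because C8a is activated only by the twisted C6 methoxy group. Chloride may demethylate the ester through a cyclic acyloxonium ion.
- Fallback (ring closure without the benzyl group), setting out from 6 and returning at 8: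
  - H2 over Pd/C in EtOAc should give (3S)-4-(4-hydroxy-2,3-dimethoxyphenyl)-3-(methoxycarbonyl)butanoic acid F11.
  - P2O5 in MeSO3H at rt should close it to methyl (3S)-7-hydroxy-5,6-dimethoxy-1-oxotetralin-3-carboxylate F12.
  - BnBr with K2CO3 in acetone should give 8.

## Further compounds

F1 | step 11 | (3S)-7-(benzyloxy)-3-(benzyloxymethyl)-5,6-dimethoxy-1-tetralone | O=C1C[C@@H](COCc2ccccc2)Cc2c(OC)c(OC)c(OCc3ccccc3)cc21
F2 | step 11 | (2S,3S)-7-(benzyloxy)-2,3-bis(benzyloxymethyl)-5,6-dimethoxy-1-tetralone | O=C1[C@H](COCc2ccccc2)[C@@H](COCc2ccccc2)Cc2c(OC)c(OC)c(OCc3ccccc3)cc21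
F3 | step 11 | (2S,3S)-7-(benzyloxy)-2,3-bis(benzyloxymethyl)-5,6-dimethoxytetralin-1-ol (C1 epimers) | OC1[C@H](COCc2ccccc2)[C@@H](COCc2ccccc2)Cc2c(OC)c(OC)c(OCc3ccccc3)cc21
F4 | step 11 | (1R,2S,3S)-7-(benzyloxy)-2,3-bis(benzyloxymethyl)-1-(4-hydroxy-3-methoxyphenyl)-5,6-dimethoxytetralin | COc1cc([C@@H]2c3cc(OCc4ccccc4)c(OC)c(OC)c3C[C@H](COCc3ccccc3)[C@H]2COCc2ccccc2)ccc1O
F5 | step 12 | (1S,2S,3S)-7-(benzyloxy)-1-[4-(benzyloxy)-3-methoxyphenyl]-2,3-bis(benzyloxymethyl)-5,6-dimethoxytetralin-1-ol | COc1cc([C@]2(O)c3cc(OCc4ccccc4)c(OC)c(OC)c3C[C@H](COCc3ccccc3)[C@H]2COCc2ccccc2)ccc1OCc1ccccc1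
F6 | step 4 | [4-(benzyloxy)-2,3-dimethoxyphenyl]methanol | OCc1ccc(OCc2ccccc2)c(OC)c1OC
F7 | step 4 | 1-(benzyloxy)-4-(bromomethyl)-2,3-dimethoxybenzene | BrCc1ccc(OCc2ccccc2)c(OC)c1OC
F8 | step 4 | tert-butyl 4-[(4S)-4-benzyl-2-oxo-1,3-oxazolidin-3-yl]-4-oxobutanoate | CC(C)(C)OC(=O)CCC(=O)N1[C@@H](Cc2ccccc2)COC1=O
F9 | step 4 | tert-butyl (3S)-4-[4-(benzyloxy)-2,3-dimethoxyphenyl]-3-{[(4S)-4-benzyl-2-oxo-1,3-oxazolidin-3-yl]carbonyl}butanoate | CC(C)(C)OC(=O)C[C@H](Cc1ccc(OCc2ccccc2)c(OC)c1OC)C(=O)N1[C@@H](Cc2ccccc2)COC1=O
F10 | step 4 | 4-tert-butyl 1-methyl (2S)-2-[4-(benzyloxy)-2,3-dimethoxybenzyl]butanedioate | COC(=O)[C@H](CC(=O)OC(C)(C)C)Cc1ccc(OCc2ccccc2)c(OC)c1OC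
F11 | step 5 | (3S)-4-(4-hydroxy-2,3-dimethoxyphenyl)-3-(methoxycarbonyl)butanoic acid | COC(=O)[C@H](CC(=O)O)Cc1ccc(O)c(OC)c1OC
F12 | step 5 | methyl (3S)-7-hydroxy-5,6-dimethoxy-1-oxotetralin-3-carboxylate | COC(=O)[C@@H]1CC(=O)c2cc(O)c(OC)c(OC)c2C1
A1 | alternative 1 | (E)-3-[4-(benzyloxy)-3-methoxyphenyl]allyl 2-[4-(benzyloxy)-2,3-dimethoxybenzyl]-3-(trans-2,5-dimethylpyrrolidin-1-yl)-3-oxopropanoate (from one enantiomer of the pyrrolidine; the structures of A1 and A2 do not show its hand) | COc1cc(/C=C/COC(=O)C(Cc2ccc(OCc3ccccc3)c(OC)c2OC)C(=O)N2C(C)CCC2C)ccc1OCc1ccccc1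
A2 | alternative 1 | aryltetralin fused γ-lactone (C9–O–C10=O) with the trans-2,5-dimethylpyrrolidine carboxamide on C3 | COc1cc([C@@H]2c3cc(OCc4ccccc4)c(OC)c(OC)c3C[C@]5(C(=O)N6C(C)CCC6C)C(=O)OC[C@@H]25)ccc1OCc1ccccc1
A3 | alternative 2 | (3S)-4-[4-(benzyloxy)-6-(4-hydroxy-3-methoxybenzyl)-2,3-dimethoxyphenyl]-3-(benzyloxymethyl)butanal | COc1cc(Cc2cc(OCc3ccccc3)c(OC)c(OC)c2C[C@H](COCc2ccccc2)CC=O)ccc1O
A4 | alternative 2 | (1R,2S,3S)-7-(benzyloxy)-3-(benzyloxymethyl)-1-(4-hydroxy-3-methoxyphenyl)-5,6-dimethoxytetralin-2-carbaldehyde | COc1cc([C@@H]2c3cc(OCc4ccccc4)c(OC)c(OC)c3C[C@H](COCc3ccccc3)[C@H]2C=O)ccc1O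
A5 | alternative 3 | 2-[4-(benzyloxy)-3-methoxyphenyl]-trans-3,4-bis(benzyloxymethyl)cyclobutan-1-one (C2 of the ring enolizable and undefined) | COc1cc(C2C(=O)[C@H](COCc3ccccc3)[C@H]2COCc2ccccc2)ccc1OCc1ccccc1
A6 | alternative 3 | 4-(benzyloxy)-2,3-dimethoxy-6-(trimethylsilyl)phenyl trifluoromethanesulfonate | COc1c(OC)c(OCc2ccccc2)cc([Si](C)(C)C)c1OS(=O)(=O)C(F)(F)F
A7 | alternative 3 | all-trans 7-(benzyloxy)-1-[4-(benzyloxy)-3-methoxyphenyl]-2,3-bis(benzyloxymethyl)-5,6-dimethoxytetral-4-one | COc1cc([C@@H]2c3cc(OCc4ccccc4)c(OC)c(OC)c3C(=O)[C@H](COCc3ccccc3)[C@H]2COCc2ccccc2)ccc1OCc1ccccc1
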